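The data are simulated with constants of no real substance.

The earlier runs share one charge of substrate, reagent and second catalyst, and dusk, autumn and midnight differ in [free catalyst].

| setting | dusk | autumn | midnight | Monday's | Wednesday's | Sunday's |
|---|---|---|---|---|---|---|
| substrate | 0.18 M | 0.18 M | 0.18 M | 0.18 M | 0.18 M (fed, over 20 h) | 0.18 M |
| reagent | 0.36 M | 0.36 M | 0.36 M | 0.360 M (fed, over 20 h) | 0.360 M | 0.360 M |
| free catalyst | 1.8 mM | 1.2 mM | 2.7 mM | 1.8 mM | 1.8 mM | 1.8 mM |
| second catalyst | 0.90 mM | 0.90 mM | 0.90 mM | 0.90 mM | 0.90 mM | 0.90 mM |
| remark | run made earlier | run made earlier | run made earlier | all else is in the flask from the start; the feed brings no volume worth counting | all else is in the flask from the start; the feed brings no volume worth counting | everything together at the start |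
| time |  |  |  | 2.0 d | 2.0 d | 2.0 d |

| dusk: time / h | dusk: target / % | autumn: time / d | autumn: target / % | midnight: time / d | midnight: target / % |
|---|---|---|---|---|---|
| 5.00 | 0 | 0.208 | 1 | 0.208 | 3 |
| 10.0 | 3 | 0.333 | 2 | 0.333 | 4 |
| 15.0 | 1 | 0.500 | 3 | 0.500 | 7 |
| 20.0 | 3 | 0.833 | 0 | 0.833 | 11 |
| 25.0 | 5 | 1.67 | 11 | 1.67 | 16 |
| 30.0 | 10 | 2.50 | 13 | 2.50 | 23 |

(readings scatter by 1.5 percentage points)



- the best flask by amount of target, in percent of the substrate charged; "all alike" if 1.5 percentage points covers them all (Monday's / Wednesday's / Sunday's / all alike)
- amount of target at the end, in percent of the substrate charged, Monday's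
- amount of target at the end, in percent of the substrate charged, Wednesday's
- amount of target at the end, in percent of the substrate charged, Sunday's

The forecast's slopes suggest a rate roughly proportional to [free catalyst], so the useful clock is the scaled time, the time of a reading multiplied by its [free catalyst] and divided by dusk's 1.8 mM. Each asked flask stands at a scaled time of 2.00 d. The clock passes a first test: midnight's reading at 0.833 d has a scaled time of 1.25 d and shows 11%, while dusk's reading at 30.0 h, the same scaled time, shows 10%. Autumn's last reading stands at a scaled time of 1.67 d with 13%, and midnight's reading at 1.67 d stands at a scaled time of 2.50 d with 16%, so the estimate here, read between them, is 14.2% of target.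

Substrate is the limiting reagent, at 0.18 M against 0.360 M of reagent, and its ledger has these entries. On this estimate target takes 14.2% of the substrate. At one reagent per target this costs 7.10% of the reagent charge, which Monday's feed delivers within 1.42 h, far inside its 20 h. The remaining 85.8% of the substrate stands unread, as the readings are of target. This reckoning puts all three flasks at 14.2% and calls them alike, which for the two fed flasks is an assumption.

The forecast differs on the feeds: it gives Monday's 11.5%, Wednesday's 11.5% and Sunday's 14%, names Sunday's as best, and warns that “Substrate and reagent orders were never tested”.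

Monday's gives 15.4%, Wednesday's 15.1% and Sunday's 15.8%, so the answer is all alike; Sunday's stands 1.6 percentage points above the estimate.

    substrate + free catalyst → free catalyst + open intermediate (k = 0.00660 M⁻¹ s⁻¹)
    second catalyst + open intermediate ⇌ catalyst intermediate (K = 23.0 M⁻¹, k = 0.0560 M⁻¹ s⁻¹)
    reagent + catalyst intermediate → second catalyst + target (k = 0.110 M⁻¹ s⁻¹)
    substrate + second catalyst ⇌ idle complex, settled at all times (K = 28.0 M⁻¹)
    substrate + open intermediate → side product (k = 8.90 × 10⁻⁴ M⁻¹ s⁻¹)

In Monday's at the end the unread entry holds 79.0% of side product, beside 4.01% of substrate and 1.52% of open intermediate. Striking the conversion of substrate + open intermediate into side product lifts Monday's target from 15.4% to 73.1%. Monday's flask read at 5.0 d, a scaled time of 5.00 d against 2.00 d, holds 20.1% of target beside 79.7% of side product, with substrate down to 0.17%.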